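**Strategy.** The cyclohexene of the target (C1 quaternary with methyl and styryl, C2, C3, C4(Me)=C5, C6 carrying the coumarin) has an alkene carbon on each stereocentre: the styryl α-carbon on C1 and C5 on C6. Joining these two carbons gives a cyclobutene (Cα=C5 between C1 and C6) that already holds both stereocentres, with a 3-methylbut-3-enyl chain on C1. One ruthenium-catalysed ring-rearrangement metathesis then opens the strained four-membered ring and closes the six-membered ring through C4=C5, leaving vinyl on C1 for a final Heck coupling. The cyclobutene arises from an auxiliary-controlled, phenol-tethered keteniminium [2+2] cycloaddition on an E-trisubstituted styrene.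

Key step: step 10

Assumption: the cycloaddition of step 6 is taken to follow the usual substitution rule (keteniminium carbon to the less substituted alkene carbon, giving the bridged 2,4-methanochromanone) and an in-plane attack model in which the (2S,5S)-amine leads to the (2R,4R,9S) ketone; the fused regioisomer would give the same cyclobutene 18 after steps 7 to 9, and an opposite sense of induction would be corrected with the (2R,5R)-amine.

**Step 1**
Reactants: 1 4-bromo-2-methylbut-1-ene; 2 lithium acetylide–ethane-1,2-diamine complex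
Product: 3 2-methylhex-1-en-5-yne
Conditions: DMSO, 0 °C to rt
Reagents that add atoms: none
Why: SN2 alkylation of an acetylide anion by a primary bromide in DMSO (terminal alkyne synthesis) should outrun elimination, and the volatile enyne is purified by distillation.

**Step 2**
Reactants: 3 2-methylhex-1-en-5-yne; 4 2-iodo-1,3-dimethoxybenzene
Product: 6 2-[(1E)-2,5-dimethylhexa-1,5-dien-1-yl]-1,3-dimethoxybenzene, via alkenylalane 5 (not isolated)
Conditions: Me3Al (2 equiv), Cp2ZrCl2 (0.25 equiv), CH2Cl2, 0 °C to rt; then 4, Pd(PPh3)4 (5 mol%), ZnCl2 (cat.), THF, 50 °C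
Reagents that add atoms: trimethylaluminium C[Al](C)C
Why: Zirconium-catalysed Negishi carboalumination adds Me–Al syn across the terminal alkyne only (the 1,1-disubstituted alkene is inert), and the alkenylalane then undergoes palladium-catalysed Negishi cross-coupling with retention, so the aryl group ends cis to the new methyl group (E-alkene).

**Step 3**
Reactants: 6 2-[(1E)-2,5-dimethylhexa-1,5-dien-1-yl]-1,3-dimethoxybenzene
Product: 7 2-[(1E)-2,5-dimethylhexa-1,5-dien-1-yl]-3-methoxyphenol
Conditions: NaSEt (3 equiv), DMF, 130 °C; then 0.5 M HCl, 0 °C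
Reagents that add atoms: none
Why: Thiolate SN2 O-demethylation of an aryl methyl ether: the two methoxy groups are equivalent, the phenoxide formed shuts down a second demethylation, and neither alkene reacts with the anion.

**Step 4**
Reactants: 8 chloroacetyl chloride; 9 (2S,5S)-2,5-dimethylpyrrolidine
Product: 10 2-chloro-1-[(2S,5S)-2,5-dimethylpyrrolidin-1-yl]ethan-1-one
Conditions: Et3N, CH2Cl2, 0 °C
Reagents that add atoms: none
Why: Amide formation from an acyl chloride and a secondary amine (Schotten–Baumann-type acylation), the acyl chloride being far more electrophilic than the alkyl chloride; the two stereocentres of the amine are not touched.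

**Step 5**
Reactants: 7 2-[(1E)-2,5-dimethylhexa-1,5-dien-1-yl]-3-methoxyphenol; 10 2-chloro-1-[(2S,5S)-2,5-dimethylpyrrolidin-1-yl]ethan-1-one
Product: 11 2-{2-[(1E)-2,5-dimethylhexa-1,5-dien-1-yl]-3-methoxyphenoxy}-1-[(2S,5S)-2,5-dimethylpyrrolidin-1-yl]ethan-1-one
Conditions: K2CO3, NaI (cat.), DMF, 60 °C
Reagents that add atoms: none
Why: Williamson ether synthesis: the phenoxide displaces the chloride of the primary α-chloro amide under iodide catalysis, which a hindered phenol tolerates.

**Step 6**
Reactants: 11 2-{2-[(1E)-2,5-dimethylhexa-1,5-dien-1-yl]-3-methoxyphenoxy}-1-[(2S,5S)-2,5-dimethylpyrrolidin-1-yl]ethan-1-one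
Product: 14 (2R,4R,9S)-5-methoxy-9-methyl-9-(3-methylbut-3-en-1-yl)-2H-2,4-methanochromen-3(4H)-one, via keteniminium triflate 12 (not isolated), via cyclobutaniminium triflate 13 (not isolated)
Conditions: Tf2O, 2,4,6-collidine, ClCH2CH2Cl (0.01 M), −20 °C to 80 °C; then aq NaHCO3, 40 °C
Reagents that add atoms: water O
Why: Tf2O and collidine turn the amide into a keteniminium ion that engages only the neighbouring E-alkene (Ghosez keteniminium–alkene [2+2] cycloaddition, intramolecular, so the remote isopropenyl group cannot compete): its central carbon bonds in plane to the benzylic CH, the tertiary cation closes on the same alkene face onto the enamine carbon so that the E-geometry places methyl cis to the arene, and the methyl groups of the C2-symmetric pyrrolidine leave one half-space open for this second bond, which fixes C2, C4 and C9 together before the iminium ion is hydrolysed.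

**Step 7**
Reactants: 14 (2R,4R,9S)-5-methoxy-9-methyl-9-(3-methylbut-3-en-1-yl)-2H-2,4-methanochromen-3(4H)-one
Product: 15 (2R,3R)-2-(2-hydroxy-6-methoxyphenyl)-3-methyl-3-(3-methylbut-3-en-1-yl)cyclobutan-1-one
Conditions: SmI2 (2.5 equiv), THF/MeOH, −78 °C
Reagents that add atoms: none
Why: Samarium diiodide reduction of an α-heterosubstituted ketone: two single-electron transfers to the strained ketone expel the α-aryloxide from C2, the samarium enolate is protonated by methanol at −78 °C, and the bicycle opens to the monocyclic ketone with the benzylic and quaternary centres unchanged.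

**Step 8**
Reactants: 15 (2R,3R)-2-(2-hydroxy-6-methoxyphenyl)-3-methyl-3-(3-methylbut-3-en-1-yl)cyclobutan-1-one
Product: 16 N'-[(2R,3R)-2-(2-hydroxy-6-methoxyphenyl)-3-methyl-3-(3-methylbut-3-en-1-yl)cyclobutylidene]-2,4,6-tri(propan-2-yl)benzenesulfonohydrazide
Conditions: 2,4,6-triisopropylbenzenesulfonohydrazide (1.1 equiv), THF, rt
Reagents that add atoms: 2,4,6-tri(propan-2-yl)benzenesulfonohydrazide CC(C)c1cc(C(C)C)c(S(=O)(=O)NN)c(C(C)C)c1
Why: Condensation of the strained, electrophilic cyclobutanone with the sulfonyl hydrazide should proceed without acid at room temperature, which keeps the enolisable benzylic α-carbon configurationally intact.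

**Step 9**
Reactants: 16 N'-[(2R,3R)-2-(2-hydroxy-6-methoxyphenyl)-3-methyl-3-(3-methylbut-3-en-1-yl)cyclobutylidene]-2,4,6-tri(propan-2-yl)benzenesulfonohydrazide
Product: 18 3-methoxy-2-[(1R,4R)-4-methyl-4-(3-methylbut-3-en-1-yl)cyclobut-2-en-1-yl]phenol, via cyclobutenyllithium 17 (not isolated)
Conditions: n-BuLi (3.3 equiv), THF, −78 °C to 0 °C; then H2O
Reagents that add atoms: none
Why: Shapiro reaction: after deprotonation of OH and NH, n-BuLi removes a proton from the CH2 group syn to the sulfonamide nitrogen (the less substituted α-carbon), loss of sulfinate and N2 gives the cyclobutenyllithium, and protonation places the alkene between the former carbonyl carbon and that CH2 without touching either stereocentre.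

**Step 10**
Reactants: 18 3-methoxy-2-[(1R,4R)-4-methyl-4-(3-methylbut-3-en-1-yl)cyclobut-2-en-1-yl]phenol
Product: 19 2-[(1R,6R)-6-ethenyl-3,6-dimethylcyclohex-2-en-1-yl]-3-methoxyphenol
Conditions: second-generation Grubbs catalyst RuCl2(=CHPh)(PCy3)(H2IMes) (5 mol%), ethene (1 atm), CH2Cl2 (0.01 M), 40 °C
Reagents that add atoms: none
Why: Ru=CH2, formed from the benzylidene under ethene, undergoes [2+2] cycloaddition with the strained cyclobutene alkene with ruthenium on C5, the carbon remote from the quaternary centre, and cycloreversion releases the ring strain, leaving CH=CH2 on C1 and a ruthenium alkylidene on C5. This alkylidene adds across the 1,1-disubstituted alkene of the side chain and cycloreverts, which forms C4=C5, closes the six-membered ring by ring-closing metathesis and regenerates Ru=CH2. The sequence is a ring-rearrangement metathesis (ring opening of a strained cycloalkene followed by ring closure onto a tethered alkene), a known reaction class. No stereocentre is formed: C1 and C6 are not touched, so methyl cis to aryl on the cyclobutene becomes vinyl cis to aryl on the cyclohexene. The step needs ruthenium on C5 and six- rather than five-membered closure; both follow from the neopentyl position of Cα, which is slow to carry ruthenium, and if ethene caps both ends as a triene the catalyst still loads first on the C5 vinyl group. The vinyl group on the quaternary carbon and the trisubstituted ring alkene of the product are poor substrates, so the reaction should stop there.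

**Step 11**
Reactants: 19 2-[(1R,6R)-6-ethenyl-3,6-dimethylcyclohex-2-en-1-yl]-3-methoxyphenol
Product: 20 3-[(1R,6R)-6-ethenyl-3,6-dimethylcyclohex-2-en-1-yl]-2-hydroxy-4-methoxybenzaldehyde
Conditions: MgCl2, Et3N, (CH2O)n, THF, reflux; then 0.5 M HCl, 0 °C
Reagents that add atoms: formaldehyde (as paraformaldehyde) C=O
Why: Magnesium phenoxide-directed ortho-formylation (Casnati–Skattebøl reaction): formaldehyde is delivered through the chelate to the only free ortho position, which is also para to the methoxy group, and a second formaldehyde oxidises the benzylic alkoxide to the aldehyde.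

**Step 12**
Reactants: 20 3-[(1R,6R)-6-ethenyl-3,6-dimethylcyclohex-2-en-1-yl]-2-hydroxy-4-methoxybenzaldehyde
Product: 22 8-[(1R,6R)-6-ethenyl-3,6-dimethylcyclohex-2-en-1-yl]-7-methoxy-2H-chromen-2-one, via acyl ylide 21 (not isolated)
Conditions: Ph3P=C=C=O (1.2 equiv), toluene, reflux
Reagents that add atoms: (triphenyl-λ5-phosphanylidene)ethenone O=C=C=P(c1ccccc1)(c1ccccc1)c1ccccc1
Why: The phenol adds across the ketene unit of the Bestmann ylide to give a stabilised acyl ylide whose intramolecular Wittig reaction with the ortho aldehyde can only give the cis alkene of the lactone, so the coumarin should form at 110 °C without a separate isomerisation.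

**Step 13**
Reactants: 23 7-hydroxy-2H-chromen-2-one
Product: 24 7-hydroxy-8-iodo-2H-chromen-2-one
Conditions: I2, KI, 20% aq NH3, rt; then dilute H2SO4
Reagents that add atoms: iodine II
Why: Electrophilic aromatic iodination of the phenoxide, which goes to C8, the ortho position between the hydroxyl group and the ring oxygen.

**Step 14**
Reactants: 24 7-hydroxy-8-iodo-2H-chromen-2-one
Product: 25 8-iodo-7-methoxy-2H-chromen-2-one
Conditions: MeI, K2CO3, acetone, reflux
Reagents that add atoms: iodomethane CI
Why: Williamson O-methylation of the phenoxide; the lactone survives the weak base.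

**Step 15**
Reactants: 22 8-[(1R,6R)-6-ethenyl-3,6-dimethylcyclohex-2-en-1-yl]-7-methoxy-2H-chromen-2-one; 25 8-iodo-7-methoxy-2H-chromen-2-one
Product: 26 8-[(E)-2-[(1R,2R)-2-(7-methoxy-2-oxo-2H-chromen-8-yl)-1,4-dimethylcyclohex-3-en-1-yl]ethenyl]-7-methoxy-2H-chromen-2-one
Conditions: Pd(OAc)2 (10 mol%), Bu4NCl, NaHCO3, DMF, 90 °C
Reagents that add atoms: none
Why: Mizoroki–Heck reaction under Jeffery conditions: the arylpalladium iodide inserts the monosubstituted alkene with aryl on the terminal carbon, and syn β-hydride elimination, possible only towards the benzylic side because C1 is quaternary, gives the E-styryl unit without alkene migration or any change at the stereocentres.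

**Compound list**

1 | 4-bromo-2-methylbut-1-ene | C=C(C)CCBr | starting material
2 | lithium acetylide–ethane-1,2-diamine complex | [Li+].[C-]#C.NCCN | starting material
3 | 2-methylhex-1-en-5-yne | C=C(C)CCC#C | intermediate
4 | 2-iodo-1,3-dimethoxybenzene | COc1cccc(OC)c1I | starting material
5 | [(1E)-2,5-dimethylhexa-1,5-dien-1-yl]dimethylalumane | C[Al](C)/C=C(\C)CCC(C)=C | intermediate
6 | 2-[(1E)-2,5-dimethylhexa-1,5-dien-1-yl]-1,3-dimethoxybenzene | COc1cccc(OC)c1/C=C(\C)CCC(C)=C | intermediate
7 | 2-[(1E)-2,5-dimethylhexa-1,5-dien-1-yl]-3-methoxyphenol | COc1cccc(O)c1/C=C(\C)CCC(C)=C | intermediate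
8 | chloroacetyl chloride | ClCC(Cl)=O | starting material
9 | (2S,5S)-2,5-dimethylpyrrolidine | C[C@H]1CC[C@H](C)N1 | starting material
10 | 2-chloro-1-[(2S,5S)-2,5-dimethylpyrrolidin-1-yl]ethan-1-one | O=C(CCl)N1[C@@H](C)CC[C@@H]1C | intermediate
11 | 2-{2-[(1E)-2,5-dimethylhexa-1,5-dien-1-yl]-3-methoxyphenoxy}-1-[(2S,5S)-2,5-dimethylpyrrolidin-1-yl]ethan-1-one | COc1cccc(OCC(=O)N2[C@@H](C)CC[C@@H]2C)c1/C=C(\C)CCC(C)=C | intermediate
12 | (2S,5S)-1-(2-{2-[(1E)-2,5-dimethylhexa-1,5-dien-1-yl]-3-methoxyphenoxy}ethenylidene)-2,5-dimethylpyrrolidin-1-ium trifluoromethanesulfonate | COc1cccc(OC=C=[N+]2[C@@H](C)CC[C@@H]2C)c1/C=C(\C)CCC(C)=C.[O-]S(=O)(=O)C(F)(F)F | intermediate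
13 | (2S,5S)-1-[(2R,4R,9S)-5-methoxy-9-methyl-9-(3-methylbut-3-en-1-yl)-2H-2,4-methanochromen-3(4H)-ylidene]-2,5-dimethylpyrrolidin-1-ium trifluoromethanesulfonate | COc1cccc2c1[C@@H]1C(=[N+]3[C@@H](C)CC[C@@H]3C)[C@H](O2)[C@@]1(C)CCC(C)=C.[O-]S(=O)(=O)C(F)(F)F | intermediate
14 | (2R,4R,9S)-5-methoxy-9-methyl-9-(3-methylbut-3-en-1-yl)-2H-2,4-methanochromen-3(4H)-one | COc1cccc2c1[C@@H]1C(=O)[C@H](O2)[C@@]1(C)CCC(C)=C | intermediate
15 | (2R,3R)-2-(2-hydroxy-6-methoxyphenyl)-3-methyl-3-(3-methylbut-3-en-1-yl)cyclobutan-1-one | COc1cccc(O)c1[C@@H]1C(=O)C[C@@]1(C)CCC(C)=C | intermediate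
16 | N'-[(2R,3R)-2-(2-hydroxy-6-methoxyphenyl)-3-methyl-3-(3-methylbut-3-en-1-yl)cyclobutylidene]-2,4,6-tri(propan-2-yl)benzenesulfonohydrazide | COc1cccc(O)c1[C@@H]1C(=NNS(=O)(=O)c2c(C(C)C)cc(C(C)C)cc2C(C)C)C[C@@]1(C)CCC(C)=C | intermediate
17 | lithium 2-[(1R,4R)-2-lithio-4-methyl-4-(3-methylbut-3-en-1-yl)cyclobut-2-en-1-yl]-3-methoxyphenolate | COc1cccc(O[Li])c1[C@@H]1C([Li])=C[C@@]1(C)CCC(C)=C | intermediate
18 | 3-methoxy-2-[(1R,4R)-4-methyl-4-(3-methylbut-3-en-1-yl)cyclobut-2-en-1-yl]phenol | COc1cccc(O)c1[C@@H]1C=C[C@@]1(C)CCC(C)=C | intermediate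
19 | 2-[(1R,6R)-6-ethenyl-3,6-dimethylcyclohex-2-en-1-yl]-3-methoxyphenol | C=C[C@@]1(C)CCC(C)=C[C@H]1c1c(OC)cccc1O | intermediate
20 | 3-[(1R,6R)-6-ethenyl-3,6-dimethylcyclohex-2-en-1-yl]-2-hydroxy-4-methoxybenzaldehyde | C=C[C@@]1(C)CCC(C)=C[C@H]1c1c(OC)ccc(C=O)c1O | intermediate
21 | 6-[(1R,6R)-6-ethenyl-3,6-dimethylcyclohex-2-en-1-yl]-2-formyl-5-methoxyphenyl (triphenyl-λ5-phosphanylidene)acetate | C=C[C@@]1(C)CCC(C)=C[C@H]1c1c(OC)ccc(C=O)c1OC(=O)C=P(c1ccccc1)(c1ccccc1)c1ccccc1 | intermediate
22 | 8-[(1R,6R)-6-ethenyl-3,6-dimethylcyclohex-2-en-1-yl]-7-methoxy-2H-chromen-2-one | C=C[C@@]1(C)CCC(C)=C[C@H]1c1c(OC)ccc2ccc(=O)oc12 | intermediate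
23 | 7-hydroxy-2H-chromen-2-one | Oc1ccc2ccc(=O)oc2c1 | starting material
24 | 7-hydroxy-8-iodo-2H-chromen-2-one | Oc1ccc2ccc(=O)oc2c1I | intermediate
25 | 8-iodo-7-methoxy-2H-chromen-2-one | COc1ccc2ccc(=O)oc2c1I | intermediate
26 | 8-[(E)-2-[(1R,2R)-2-(7-methoxy-2-oxo-2H-chromen-8-yl)-1,4-dimethylcyclohex-3-en-1-yl]ethenyl]-7-methoxy-2H-chromen-2-one | COc1ccc2ccc(=O)oc2c1/C=C/[C@@]1(C)CCC(C)=C[C@H]1c1c(OC)ccc2ccc(=O)oc12 | target

**Step count and risks**

Total step count: 15. Longest linear sequence: 12 steps (steps 1, 2, 3, 5, 6, 7, 8, 9, 10, 11, 12, 15).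

Three steps most likely to fail:

Step 6. The pyrrolidinium auxiliary may discriminate the two alkene faces poorly, or the cationic keteniminium may attack the electron-rich arene before it reaches the alkene. The fallback uses a neutral ketene and a resolution. Setting out from phenol 7, O-alkylation with methyl bromoacetate (K2CO3, acetone) should give methyl {2-[(1E)-2,5-dimethylhexa-1,5-dien-1-yl]-3-methoxyphenoxy}acetate F1. LiOH followed by cold dilute HCl gives {2-[(1E)-2,5-dimethylhexa-1,5-dien-1-yl]-3-methoxyphenoxy}acetic acid F2, and oxalyl chloride gives the acid chloride F3. Et3N in refluxing toluene at high dilution generates the aryloxyketene F4, which does not acylate arenes; its intramolecular ketene–alkene [2+2] cycloaddition should give the racemic bridged ketone F5. Preparative chromatography on a chiral stationary phase then delivers 14, where the fallback rejoins the route.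

Step 10. Ring-opening metathesis polymerisation of the cyclobutene, or ring opening that is not followed by ring closure, may outrun the rearrangement. The fallback separates the two metathesis events. From 18, ethenolysis with first-generation Grubbs catalyst RuCl2(=CHPh)(PCy3)2 under ethene pressure should give the triene 2-[(3R,4R)-4-ethenyl-4,7-dimethylocta-1,7-dien-3-yl]-3-methoxyphenol F6; this catalyst opens strained rings but does not readily form trisubstituted alkenes. Ring-closing metathesis of F6 with Hoveyda–Grubbs second-generation catalyst RuCl2(=CH-2-iPrOC6H4)(H2IMes) in refluxing toluene under an argon sparge, which removes ethene, then gives 19, where the route is rejoined.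

Step 7. Once the ether bridge is cut, the benzylic carbon is α to the ketone and may lose its configuration by enolisation during the reduction or the hydrazone formation. The fallback is a Kishner–Leonard eliminative reduction that bypasses steps 7 to 9. From 14, hydrazine hydrate in ethanol should give the hydrazone (2R,4R,9S)-3-hydrazinylidene-5-methoxy-9-methyl-9-(3-methylbut-3-en-1-yl)-3,4-dihydro-2H-2,4-methanochromene F7. KOtBu in DMSO at room temperature then expels the aryloxide from the α-carbon, the vinyl diazene loses N2, and cyclobutene 18 forms directly, so the benzylic centre is never enolisable. The route is rejoined at 18.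

**Further compounds**

F1 | step 6 | methyl {2-[(1E)-2,5-dimethylhexa-1,5-dien-1-yl]-3-methoxyphenoxy}acetate | COC(=O)COc1cccc(OC)c1/C=C(\C)CCC(C)=C
F2 | step 6 | {2-[(1E)-2,5-dimethylhexa-1,5-dien-1-yl]-3-methoxyphenoxy}acetic acid | OC(=O)COc1cccc(OC)c1/C=C(\C)CCC(C)=C
F3 | step 6 | {2-[(1E)-2,5-dimethylhexa-1,5-dien-1-yl]-3-methoxyphenoxy}acetyl chloride | ClC(=O)COc1cccc(OC)c1/C=C(\C)CCC(C)=C
F4 | step 6 | 2-{2-[(1E)-2,5-dimethylhexa-1,5-dien-1-yl]-3-methoxyphenoxy}ethen-1-one | O=C=COc1cccc(OC)c1/C=C(\C)CCC(C)=C
F5 | step 6 | racemic 5-methoxy-9-methyl-9-(3-methylbut-3-en-1-yl)-2H-2,4-methanochromen-3(4H)-one (racemate of 14; one enantiomer drawn) | COc1cccc2c1[C@@H]1C(=O)[C@H](O2)[C@@]1(C)CCC(C)=C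
F6 | step 10 | 2-[(3R,4R)-4-ethenyl-4,7-dimethylocta-1,7-dien-3-yl]-3-methoxyphenol | C=C[C@@H](c1c(OC)cccc1O)[C@@](C)(C=C)CCC(C)=C
F7 | step 7 | (2R,4R,9S)-3-hydrazinylidene-5-methoxy-9-methyl-9-(3-methylbut-3-en-1-yl)-3,4-dihydro-2H-2,4-methanochromene | COc1cccc2c1[C@@H]1C(=NN)[C@H](O2)[C@@]1(C)CCC(C)=C
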